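**Retrosynthetic overview**
- Hansforester A (all four carbinol centres R) comes from its hexabenzyl ether by one global hydrogenolysis; that ether comes from a four-unit acid and a (R)-1-arylpropan-2-ol by acyl C–O esterification.
- Both aryl-CO–O–CH(CH3)CH2CO2H units come from a hindered benzoic acid and (S)-β-butyrolactone by alkyl C–O bond formation with inversion (a new single-insertion ring opening, used twice).
- The central benzoic acid comes from C–H formylation and oxidation of the resorcinol ring after its side-chain alcohol has been esterified.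
- One alcohol, made from an aryl Grignard reagent and (R)-propylene oxide, serves as both 2-hydroxypropyl arene units.
- No ring is formed: the benzene rings are bought intact, and the only ring event is opening of the β-lactone (twice).

Assumption: 1, 4, 5 and 8 are bought as catalogue compounds; (S)-8 is sold as the single enantiomer, though it costs more than the racemate.

**Step 1**
Reactants: 1 methyl 2,4-dihydroxy-6-methylbenzoate (methyl orsellinate)
Product: 3 2,4-bis(benzyloxy)-6-methylbenzoic acid, via methyl 2,4-bis(benzyloxy)-6-methylbenzoate 2 (not isolated)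
Conditions: BnBr (2.4 equiv), K2CO3, DMSO, 50 °C; then KOH, H2O, 95 °C; then aq HCl
Reagents that add atoms: benzyl bromide BrCc1ccccc1; potassium hydroxide [K+].[OH-]
Why: Williamson O-benzylation of both phenols, then saponification of the hindered methyl ester in the same pot (forced by KOH in DMSO/water), gives the acid; no stereocentre is involved.

**Step 2**
Reactants: 4 1,3-bis(benzyloxy)-5-bromobenzene; 5 (R)-propylene oxide [(R)-2-methyloxirane]
Product: 7 (R)-1-[3,5-bis(benzyloxy)phenyl]propan-2-ol, via 3,5-bis(benzyloxy)phenylmagnesium bromide 6 (not isolated)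
Conditions: Mg, THF, reflux; then CuI (10 mol%), 5, −30 → 0 °C; then aq NH4Cl
Reagents that add atoms: none
Why: Copper-catalysed Grignard opening of the epoxide (SN2 at the unhindered CH2) does not touch the C–O stereocentre, so (R)-5 gives the (R)-alcohol.

**Step 3**
Reactants: 3 2,4-bis(benzyloxy)-6-methylbenzoic acid; 8 (S)-β-butyrolactone [(S)-4-methyloxetan-2-one]
Product: 9 (R)-3-{[2,4-bis(benzyloxy)-6-methylbenzoyl]oxy}butanoic acid
Conditions: 3 (1.4 equiv), 8 (1.0 equiv), Cs2CO3 (10 mol%), 4 Å MS, DMF, 50 °C; then aq citric acid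
Reagents that add atoms: none
Why: Proposed new method: acid-buffered, carboxylate-catalysed single insertion of a β-lactone into the O–H bond of a di-ortho-substituted benzoic acid – the caesium aryl carboxylate (20 mol%) attacks C4 of the strained lactone through its unhindered oxygen by SN2 with alkyl–oxygen scission and inversion, so (S)-8 gives the (R)-ester; the aliphatic carboxylate formed (about one pKa unit weaker as an acid than the 2,6-disubstituted benzoic acid) is protonated at once by the excess of 3, which regenerates the aryl carboxylate and holds back a second insertion and E1cB crotonate formation, while the retention pathway through acyl attack and a mixed anhydride is disfavoured by the hindered aroyl carbon; the closest known reaction type is the carboxylate-initiated anionic ring-opening polymerisation of β-butyrolactone (alkyl–O cleavage with inversion), which has not been used as a stoichiometric, stereospecific esterification of hindered benzoic acids.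

**Step 4**
Reactants: 9 (R)-3-{[2,4-bis(benzyloxy)-6-methylbenzoyl]oxy}butanoic acid; 7 (R)-1-[3,5-bis(benzyloxy)phenyl]propan-2-ol
Product: 10 (R)-1-[3,5-bis(benzyloxy)phenyl]propan-2-yl (R)-3-{[2,4-bis(benzyloxy)-6-methylbenzoyl]oxy}butanoate
Conditions: DCC, DMAP (0.2 equiv), CH2Cl2, 0 °C → rt
Reagents that add atoms: none
Why: Steglich esterification forms the acyl C–O bond with retention at the carbinol of 7; the low DMAP loading and low temperature limit E1cB loss of the β-aroyloxy group.

**Step 5**
Reactants: 10 (R)-1-[3,5-bis(benzyloxy)phenyl]propan-2-yl (R)-3-{[2,4-bis(benzyloxy)-6-methylbenzoyl]oxy}butanoate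
Product: 12 (R)-1-[3,5-bis(benzyloxy)-2-formylphenyl]propan-2-yl (R)-3-{[2,4-bis(benzyloxy)-6-methylbenzoyl]oxy}butanoate, via aryl dimethyliminium chloride 11 (not isolated)
Conditions: POCl3 (1.3 equiv), DMF, 0 °C → rt; then H2O, 0 °C
Reagents that add atoms: N,N-dimethylformamide CN(C)C=O; water O
Why: Vilsmeier–Haack formylation attacks the only arene without an electron-withdrawing group (the orsellinate ring is deactivated by its ester), at the position ortho to the side chain and para to one OBn, because the site between the two OBn groups is more hindered.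

**Step 6**
Reactants: 12 (R)-1-[3,5-bis(benzyloxy)-2-formylphenyl]propan-2-yl (R)-3-{[2,4-bis(benzyloxy)-6-methylbenzoyl]oxy}butanoate
Product: 13 2,4-bis(benzyloxy)-6-[(R)-2-({(R)-3-[(2,4-bis(benzyloxy)-6-methylbenzoyl)oxy]butanoyl}oxy)propyl]benzoic acid
Conditions: NaClO2, NaH2PO4, 2-methyl-2-butene, t-BuOH/THF/H2O, 0 °C → rt
Reagents that add atoms: sodium chlorite [Na+].[O-]Cl=O
Why: Pinnick oxidation converts the hindered, electron-rich aldehyde into the acid under buffered conditions that leave esters and benzyl ethers intact; 2-methyl-2-butene scavenges HOCl.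

**Step 7**
Reactants: 13 2,4-bis(benzyloxy)-6-[(R)-2-({(R)-3-[(2,4-bis(benzyloxy)-6-methylbenzoyl)oxy]butanoyl}oxy)propyl]benzoic acid; 8 (S)-β-butyrolactone
Product: 14 (R)-3-({2,4-bis(benzyloxy)-6-[(R)-2-({(R)-3-[(2,4-bis(benzyloxy)-6-methylbenzoyl)oxy]butanoyl}oxy)propyl]benzoyl}oxy)butanoic acid
Conditions: 8 (0.9 equiv), Cs2CO3 (10 mol%), 4 Å MS, DMF, 50 °C; then aq citric acid; unreacted 13 recovered
Reagents that add atoms: none
Why: Proposed new method: second use of the acid-buffered, carboxylate-catalysed β-lactone single insertion of step 3 – the carboxylate of the di-ortho-substituted acid 13 opens (S)-8 at C4 by SN2 alkyl–oxygen scission with inversion to set the second (R)-butanoate centre, the hindered aroyl carbon is never activated, and keeping 13 in slight excess leaves the more acidic aryl acid as the proton buffer that stops a second insertion; the closest known reaction type is again carboxylate-initiated ring-opening polymerisation of β-butyrolactone with inversion.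

**Step 8**
Reactants: 14 (R)-3-({2,4-bis(benzyloxy)-6-[(R)-2-({(R)-3-[(2,4-bis(benzyloxy)-6-methylbenzoyl)oxy]butanoyl}oxy)propyl]benzoyl}oxy)butanoic acid; 7 (R)-1-[3,5-bis(benzyloxy)phenyl]propan-2-ol
Product: 15 hexa-O-benzyl Hansforester A [the (R)-1-[3,5-bis(benzyloxy)phenyl]propan-2-yl ester of 14]
Conditions: DCC, DMAP (0.2 equiv), CH2Cl2, 0 °C → rt
Reagents that add atoms: none
Why: Steglich esterification forms the last acyl C–O bond with retention at the carbinol of 7, under the same conditions that worked on the same acid type in step 4.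

**Step 9**
Reactants: 15 hexa-O-benzyl Hansforester A
Product: 16 Hansforester A
Conditions: H2 (1 atm), 10% Pd/C, EtOAc/THF, rt
Reagents that add atoms: none
Why: Catalytic hydrogenolysis removes the six aryl benzyl ethers; the four ester C–O bonds are homobenzylic or aliphatic, not benzylic, so they and all four stereocentres are untouched.

**Compound list**
1 | methyl 2,4-dihydroxy-6-methylbenzoate (methyl orsellinate) | COC(=O)c1c(C)cc(O)cc1O | starting material
2 | methyl 2,4-bis(benzyloxy)-6-methylbenzoate | COC(=O)c1c(C)cc(OCc2ccccc2)cc1OCc1ccccc1 | intermediate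
3 | 2,4-bis(benzyloxy)-6-methylbenzoic acid | Cc1cc(OCc2ccccc2)cc(OCc2ccccc2)c1C(=O)O | intermediate
4 | 1,3-bis(benzyloxy)-5-bromobenzene | Brc1cc(OCc2ccccc2)cc(OCc2ccccc2)c1 | starting material
5 | (R)-propylene oxide | C[C@@H]1CO1 | starting material
6 | 3,5-bis(benzyloxy)phenylmagnesium bromide | Br[Mg]c1cc(OCc2ccccc2)cc(OCc2ccccc2)c1 | intermediate
7 | (R)-1-[3,5-bis(benzyloxy)phenyl]propan-2-ol | C[C@@H](O)Cc1cc(OCc2ccccc2)cc(OCc2ccccc2)c1 | intermediate
8 | (S)-β-butyrolactone [(S)-4-methyloxetan-2-one] | C[C@H]1CC(=O)O1 | starting material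
9 | (R)-3-{[2,4-bis(benzyloxy)-6-methylbenzoyl]oxy}butanoic acid | Cc1cc(OCc2ccccc2)cc(OCc2ccccc2)c1C(=O)O[C@H](C)CC(=O)O | intermediate
10 | (R)-1-[3,5-bis(benzyloxy)phenyl]propan-2-yl (R)-3-{[2,4-bis(benzyloxy)-6-methylbenzoyl]oxy}butanoate | Cc1cc(OCc2ccccc2)cc(OCc2ccccc2)c1C(=O)O[C@H](C)CC(=O)O[C@H](C)Cc1cc(OCc2ccccc2)cc(OCc2ccccc2)c1 | intermediate
11 | aryl dimethyliminium chloride (ArCH=NMe2+ Cl−, the iminium precursor of aldehyde 12) | Cc1cc(OCc2ccccc2)cc(OCc2ccccc2)c1C(=O)O[C@H](C)CC(=O)O[C@H](C)Cc1cc(OCc2ccccc2)cc(OCc2ccccc2)c1C=[N+](C)C.[Cl-] | intermediate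
12 | (R)-1-[3,5-bis(benzyloxy)-2-formylphenyl]propan-2-yl (R)-3-{[2,4-bis(benzyloxy)-6-methylbenzoyl]oxy}butanoate | Cc1cc(OCc2ccccc2)cc(OCc2ccccc2)c1C(=O)O[C@H](C)CC(=O)O[C@H](C)Cc1cc(OCc2ccccc2)cc(OCc2ccccc2)c1C=O | intermediate
13 | 2,4-bis(benzyloxy)-6-[(R)-2-({(R)-3-[(2,4-bis(benzyloxy)-6-methylbenzoyl)oxy]butanoyl}oxy)propyl]benzoic acid | Cc1cc(OCc2ccccc2)cc(OCc2ccccc2)c1C(=O)O[C@H](C)CC(=O)O[C@H](C)Cc1cc(OCc2ccccc2)cc(OCc2ccccc2)c1C(=O)O | intermediate
14 | (R)-3-({2,4-bis(benzyloxy)-6-[(R)-2-({(R)-3-[(2,4-bis(benzyloxy)-6-methylbenzoyl)oxy]butanoyl}oxy)propyl]benzoyl}oxy)butanoic acid | Cc1cc(OCc2ccccc2)cc(OCc2ccccc2)c1C(=O)O[C@H](C)CC(=O)O[C@H](C)Cc1cc(OCc2ccccc2)cc(OCc2ccccc2)c1C(=O)O[C@H](C)CC(=O)O | intermediate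
15 | hexa-O-benzyl Hansforester A | Cc1cc(OCc2ccccc2)cc(OCc2ccccc2)c1C(=O)O[C@H](C)CC(=O)O[C@H](C)Cc1cc(OCc2ccccc2)cc(OCc2ccccc2)c1C(=O)O[C@H](C)CC(=O)O[C@H](C)Cc1cc(OCc2ccccc2)cc(OCc2ccccc2)c1 | intermediate
16 | Hansforester A | Cc1cc(O)cc(O)c1C(=O)O[C@H](C)CC(=O)O[C@H](C)Cc1cc(O)cc(O)c1C(=O)O[C@H](C)CC(=O)O[C@H](C)Cc1cc(O)cc(O)c1 | target

**Totals**
Total step count: 9. Longest linear sequence: 8 steps (steps 1, 3, 4, 5, 6, 7, 8, 9, from 1 to 16).

**Three steps most likely to fail**

Step 7 (new lactone insertion on the advanced acid 13). The likely failures are a slow reaction, or a second insertion once 13 is nearly consumed. The fallback is known chemistry; it sets out from 7 and 13 and returns at 15, replacing steps 7 and 8 by a convergent union. Alcohol 7 is acylated with diketene (cat. DMAP, CH2Cl2, 0 °C) to give (R)-1-[3,5-bis(benzyloxy)phenyl]propan-2-yl 3-oxobutanoate F5. Noyori hydrogenation with RuCl2[(S)-BINAP] (H2 50 bar, CH2Cl2/EtOH, 50 °C; benzyl ethers survive) gives (R)-1-[3,5-bis(benzyloxy)phenyl]propan-2-yl (S)-3-hydroxybutanoate F6. Mitsunobu esterification of 13 with F6 (PPh3, DIAD, toluene, 0 °C → rt) inverts the carbinol to (R) without activating the hindered aroyl carbon and gives 15 directly.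

Step 3 (first use of the new lactone insertion). The likely failures are oligo-insertion, crotonate formation, or difficult separation of 9 from excess 3. The fallback is known chemistry; it sets out from 3 and returns at 9. Oxalyl chloride with cat. DMF in CH2Cl2 converts 3 into 2,4-bis(benzyloxy)-6-methylbenzoyl chloride F1. F1 acylates commercial tert-butyl (R)-3-hydroxybutanoate (Et3N, DMAP, CH2Cl2; retention, hence the (R)-hydroxy ester) to give tert-butyl (R)-3-{[2,4-bis(benzyloxy)-6-methylbenzoyl]oxy}butanoate F2. Brief TFA/CH2Cl2 at 0 °C cleaves the tert-butyl ester and gives 9.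

Step 5 (Vilsmeier formylation). The likely failures are formylation between the two OBn groups or on the orsellinate ring. The fallback sets out from 7 (and uses 9) and returns at 13, replacing steps 4 to 6 by a halogen handle set before the esterification. NIS (cat. TFA, MeCN, 0 °C) iodinates 7 ortho to the side chain to give (R)-1-[3,5-bis(benzyloxy)-2-iodophenyl]propan-2-ol F3. DCC/DMAP coupling with 9 gives (R)-1-[3,5-bis(benzyloxy)-2-iodophenyl]propan-2-yl (R)-3-{[2,4-bis(benzyloxy)-6-methylbenzoyl]oxy}butanoate F4. Palladium-catalysed hydroxycarbonylation (Pd(OAc)2/Xantphos, CO 1 atm, KOAc, H2O, dioxane, 80 °C) converts the aryl iodide into the acid 13.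

**Further compounds**
F1 | step 3 | 2,4-bis(benzyloxy)-6-methylbenzoyl chloride | Cc1cc(OCc2ccccc2)cc(OCc2ccccc2)c1C(Cl)=O
F2 | step 3 | tert-butyl (R)-3-{[2,4-bis(benzyloxy)-6-methylbenzoyl]oxy}butanoate | Cc1cc(OCc2ccccc2)cc(OCc2ccccc2)c1C(=O)O[C@H](C)CC(=O)OC(C)(C)C
F3 | step 5 | (R)-1-[3,5-bis(benzyloxy)-2-iodophenyl]propan-2-ol | C[C@@H](O)Cc1cc(OCc2ccccc2)cc(OCc2ccccc2)c1I
F4 | step 5 | (R)-1-[3,5-bis(benzyloxy)-2-iodophenyl]propan-2-yl (R)-3-{[2,4-bis(benzyloxy)-6-methylbenzoyl]oxy}butanoate | Cc1cc(OCc2ccccc2)cc(OCc2ccccc2)c1C(=O)O[C@H](C)CC(=O)O[C@H](C)Cc1cc(OCc2ccccc2)cc(OCc2ccccc2)c1I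
F5 | step 7 | (R)-1-[3,5-bis(benzyloxy)phenyl]propan-2-yl 3-oxobutanoate | CC(=O)CC(=O)O[C@H](C)Cc1cc(OCc2ccccc2)cc(OCc2ccccc2)c1
F6 | step 7 | (R)-1-[3,5-bis(benzyloxy)phenyl]propan-2-yl (S)-3-hydroxybutanoate | C[C@H](O)CC(=O)O[C@H](C)Cc1cc(OCc2ccccc2)cc(OCc2ccccc2)c1
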